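**Plan**

1. Numbering: ring A = C1–C5 plus C10 (gem-dimethyl C4, angular CH3 on C10); ring B = C5–C10 (CH3 on C8, C8=C9); chain C11–C16 from C9 to the butenolide. "Dec" = (4aR,8aS)-2,5,5,8a-tetramethyl-3,4,4a,5,6,7,8,8a-octahydronaphthalen-1-yl, cis-fused, attached through C9.
2. Cuts, latest first: C16–butenolide (Stille); C13=C14 (Horner–Wadsworth–Emmons); C12–C13 (phosphonate alkylation); C9–C11 (Stille on a C9 enol triflate); the C1 carbonyl; C3–C4 of ring A (radical closure); C10–CH3 and C10–C1.
3. Enabling feature: ring B with its C8 methyl, a carbonyl at C9 and an isopropenyl group on C5 (C4 and one of its methyls) is (S)-carvone. The quaternary gem-dimethyl C4 next to C5 is what the tertiary radical of that isopropenyl group leaves when it adds to C3 of an acryloyl group (C1–C3) on C10.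
4. Forward: ring B is bought; C1–C3 and the C10 methyl are attached; ring A closes by hydrogen-atom-transfer radical cyclisation (6-endo); the chain is grown outward from C9 and the butenolide is coupled last.
5. Stereochemistry: C5 is the carvone stereocentre. C10 is set by methylation of the acylcarvone enolate anti to the isopropenyl group, which gives the cis fusion. 13E comes from thermodynamic control in the olefination, 15E from an (E)-stannylacrolein.

Key step: step 6

Remark: the descriptors of the target (5R,10S) correspond to a cis-fused decalin (10-CH3 and 5-H on the same face) and the route is built for that isomer; metal enolates and phosphonate anions are made and consumed in the same flask and appear in the Conditions lines, only covalent intermediates being numbered.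

**Route**

Step 1
Reactants: 1 (S)-(+)-carvone; 2 3-(tert-butyldimethylsilyloxy)propanal
Product: 3 (5S)-6-[3-(tert-butyldimethylsilyloxy)-1-hydroxypropyl]-2-methyl-5-(prop-1-en-2-yl)cyclohex-2-en-1-one
Conditions: LiN(i-Pr)2, THF, −78 °C; then 2; AcOH quench at −78 °C
Reagents that add atoms: none
Why: LiN(i-Pr)2 deprotonates carvone kinetically at the α′-methylene (C6 of carvone, the future C10) and the cross-conjugated lithium dienolate undergoes a directed aldol addition to 2, the two new stereocentres (C6 and the carbinol carbon) forming as a mixture that is erased in steps 2 and 3.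

Step 2
Reactants: 3 aldol adduct
Product: 4 (5S)-6-[3-(tert-butyldimethylsilyloxy)propanoyl]-2-methyl-5-(prop-1-en-2-yl)cyclohex-2-en-1-one
Conditions: Dess–Martin periodinane, CH2Cl2, 0 °C → rt
Reagents that add atoms: none
Why: Dess–Martin oxidation converts the β-hydroxy ketone into the 1,3-diketone under non-basic conditions that should leave the silyl ether and both alkenes alone, removing the carbinol stereocentre and making C6 enolisable.

Step 3
Reactants: 4 1,3-diketone; 5 iodomethane
Product: 6 (5R,6R)-6-[3-(tert-butyldimethylsilyloxy)propanoyl]-2,6-dimethyl-5-(prop-1-en-2-yl)cyclohex-2-en-1-one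
Conditions: K2CO3, acetone, rt
Reagents that add atoms: none
Why: C-alkylation of the chelated potassium enolate of the 2-acylcyclohexenone by the soft electrophile MeI should take place on the face opposite the neighbouring C5 isopropenyl group, which puts the new methyl trans and the acyl group cis to isopropenyl and so sets the quaternary centre (future C10) for the cis ring fusion.

Step 4
Reactants: 6 methylated diketone
Product: 7 (5R,6R)-6-(3-hydroxypropanoyl)-2,6-dimethyl-5-(prop-1-en-2-yl)cyclohex-2-en-1-one
Conditions: HF·pyridine, THF, 0 °C → rt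
Reagents that add atoms: none
Why: Fluoride-mediated desilylation under weakly acidic conditions frees the primary alcohol without the alkoxide basicity that could trigger retro-Claisen cleavage of the non-enolisable 1,3-diketone.

Step 5
Reactants: 7 hydroxy diketone
Product: 9 (5R,6R)-6-acryloyl-2,6-dimethyl-5-(prop-1-en-2-yl)cyclohex-2-en-1-one, via primary mesylate 8 (not isolated)
Conditions: MsCl, Et3N, CH2Cl2, 0 °C → rt
Reagents that add atoms: none
Why: Mesylation of the primary alcohol followed in the same flask by Et3N-induced E1cB elimination of the β-mesyloxy ketone unmasks the vinyl ketone under conditions too mild to affect the quaternary 1,3-diketone.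

Step 6
Reactants: 9 6-acryloyl-6-methylcarvone
Product: 10 (4aR,8aR)-4,4,7,8a-tetramethyl-3,4,4a,5-tetrahydronaphthalene-1,8(2H,8aH)-dione
Conditions: Fe(acac)3, PhSiH3, EtOH/HOCH2CH2OH, 60 °C, high dilution, degassed
Reagents that add atoms: none
Why: Fe(acac)3 and PhSiH3 in ethanol generate an iron hydride that transfers a hydrogen atom to the terminal CH2 of the electron-rich 1,1-disubstituted isopropenyl group (Markovnikov sense) and creates the nucleophilic tertiary radical at C4; this adds to the unsubstituted β-carbon C3 of the acryloyl group on C10, and the α-keto radical at C2 is then reduced to the enolate and protonated by the solvent. The closest known reaction type is the iron/silane hydrogen-atom-transfer reductive coupling of unactivated olefins with enones (a Giese-type radical conjugate addition), used here intramolecularly. Ring A closes in the 6-endo-trig mode, because attack at C3 gives a stabilised α-acyl radical in a six-membered ring whereas 5-exo attack at C2 would leave an unstabilised primary radical. No stereocentre is created (C4 becomes the gem-dimethyl carbon, C2 and C3 are methylenes), and the cis ring fusion is already fixed because the acryloyl and isopropenyl groups stand cis on ring B after step 3. The step needs hydrogen-atom transfer to the isopropenyl group in the presence of two enones: the acryloyl alkene is electron-poor, and the C7=C8 enone alkene is trisubstituted, conjugated and out of reach of the C4 radical (only a four-membered ring could form), so it survives as the handle for step 7.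

Step 7
Reactants: 10 cis-fused enedione
Product: 12 (4aR,8aS)-2,5,5,8a-tetramethyl-8-oxo-3,4,4a,5,6,7,8,8a-octahydronaphthalen-1-yl trifluoromethanesulfonate, via silyl enol ether 11 (not isolated)
Conditions: [CuH(PPh3)]6 (cat.), PhMe2SiH, toluene, rt; then CsF, PhNTf2, DME, rt
Reagents that add atoms: N-phenylbis(trifluoromethanesulfonimide), O=S(=O)(N(c1ccccc1)S(=O)(=O)C(F)(F)F)C(F)(F)F
Why: Copper hydride conjugate reduction (1,4-hydrosilylation) is selective for the enone over the isolated C1 ketone and gives the C8=C9 silyl enol ether regiospecifically because C10 is quaternary, and fluoride-induced desilylation in the presence of PhNTf2 then converts it into the enol triflate without a strong base or carbon nucleophile that would attack C1.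

Step 8
Reactants: 12 keto enol triflate; 13 tributyl(vinyl)stannane
Product: 14 (4aR,8aS)-8-ethenyl-4,4,7,8a-tetramethyl-3,4,4a,5,6,8a-hexahydronaphthalen-1(2H)-one
Conditions: Pd(PPh3)4, LiCl, THF, reflux
Reagents that add atoms: none
Why: Stille cross-coupling of the enol triflate with the vinylstannane in the presence of LiCl forms the C9–C11 bond under neutral conditions that the ketone tolerates, the position of the tetrasubstituted C8=C9 bond being fixed by the triflate.

Step 9
Reactants: 14 dienyl ketone
Product: 16 (4aR,8aS)-8-(2-hydroxyethyl)-4,4,7,8a-tetramethyl-3,4,4a,5,6,8a-hexahydronaphthalen-1(2H)-one, via alkylborane 15 (not isolated)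
Conditions: 9-BBN, THF, 0 °C → rt; then aq. NaOH, H2O2, 0 °C
Reagents that add atoms: hydrogen peroxide, OO
Why: Anti-Markovnikov hydroboration with bulky 9-BBN should occur only at the terminal CH2 of the vinyl group (C12), much faster than at the tetrasubstituted C8=C9 bond or the neopentyl-type C1 carbonyl, and alkaline peroxide oxidation then gives the primary alcohol.

Step 10
Reactants: 16 hydroxy ketone
Product: 18 2-Dec-ethanol, via hydrazone 17 (not isolated)
Conditions: N2H4·H2O, KOH, diethylene glycol, 130 → 200 °C, argon
Reagents that add atoms: none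
Why: Wolff–Kishner reduction converts the C1 carbonyl into CH2 by way of the hydrazone anion and loss of N2, the quaternary C10 excluding epimerisation or conjugation and the tetrasubstituted alkene and primary alcohol being inert to hot alkali.

Step 11
Reactants: 18 2-Dec-ethanol
Product: 19 2-Dec-ethyl iodide
Conditions: I2, PPh3, imidazole, CH2Cl2, 0 °C → rt
Reagents that add atoms: iodine, II
Why: Appel iodination converts the unhindered primary alcohol into the iodide by SN2 displacement of the alkoxyphosphonium ion under neutral conditions.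

Step 12
Reactants: 19 2-Dec-ethyl iodide; 20 triethyl phosphonoacetate
Product: 21 ethyl 4-Dec-2-(diethoxyphosphoryl)butanoate
Conditions: NaH, excess 20, DMF, 0 → 60 °C
Reagents that add atoms: none
Why: SN2 alkylation of the sodium salt of triethyl phosphonoacetate by the primary iodide forms the C12–C13 bond, and the new stereocentre at C13 (formed as a mixture) is of no consequence because it becomes sp2 in step 14.

Step 13
Reactants: 22 (E)-3-(tributylstannyl)prop-2-en-1-ol
Product: 23 (E)-3-(tributylstannyl)prop-2-enal
Conditions: MnO2, CH2Cl2, rt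
Reagents that add atoms: none
Why: MnO2 oxidises the allylic alcohol selectively to the enal under neutral heterogeneous conditions that preserve the acid-sensitive vinylstannane and its E geometry.

Step 14
Reactants: 21 α-substituted phosphonoacetate; 23 (E)-3-(tributylstannyl)prop-2-enal
Product: 24 ethyl (2E,4E)-2-(2-Dec-ethyl)-5-(tributylstannyl)penta-2,4-dienoate
Conditions: NaH, THF, 0 °C; then 23, 0 °C → rt
Reagents that add atoms: none
Why: Horner–Wadsworth–Emmons olefination of the α-branched phosphonoacetate anion with the enal forms C13=C14 under thermodynamic control, so that the ester should end up trans and the C12 chain cis to C15 (13E), while the 15E geometry is carried in from 23.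

Step 15
Reactants: 24 stannyl dienoate
Product: 25 (2E,4E)-2-(2-Dec-ethyl)-5-(tributylstannyl)penta-2,4-dien-1-ol
Conditions: i-Bu2AlH, CH2Cl2, −78 °C; aq. potassium sodium tartrate work-up
Reagents that add atoms: none
Why: i-Bu2AlH reduces the conjugated ester in 1,2-fashion to the allylic alcohol at low temperature without affecting the dienylstannane or the alkene geometries.

Step 16
Reactants: 25 dienylstannane alcohol; 26 4-bromofuran-2(5H)-one
Product: 27 4-[(1E,3E)-6-Dec-4-(hydroxymethyl)hexa-1,3-dien-1-yl]furan-2(5H)-one
Conditions: Pd2(dba)3, AsPh3, DMF, rt, dark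
Reagents that add atoms: none
Why: Stille cross-coupling of the (E)-dienylstannane with the vinylogous acyl bromide proceeds with retention at both sp2 carbons under base-free conditions that the butenolide and the free allylic alcohol tolerate, completing the trienyl butenolide.

**Compound list**

1 | (S)-(+)-carvone, (5S)-2-methyl-5-(prop-1-en-2-yl)cyclohex-2-en-1-one | CC1=CC[C@@H](CC1=O)C(C)=C | starting material
2 | 3-(tert-butyldimethylsilyloxy)propanal | CC(C)(C)[Si](C)(C)OCCC=O | starting material
3 | (5S)-6-[3-(tert-butyldimethylsilyloxy)-1-hydroxypropyl]-2-methyl-5-(prop-1-en-2-yl)cyclohex-2-en-1-one (epimers at C6 and the carbinol carbon) | CC1=CC[C@H](C(C)=C)C(C(O)CCO[Si](C)(C)C(C)(C)C)C1=O | intermediate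
4 | (5S)-6-[3-(tert-butyldimethylsilyloxy)propanoyl]-2-methyl-5-(prop-1-en-2-yl)cyclohex-2-en-1-one (C6 epimers and enol forms) | CC1=CC[C@H](C(C)=C)C(C(=O)CCO[Si](C)(C)C(C)(C)C)C1=O | intermediate
5 | iodomethane | CI | starting material
6 | (5R,6R)-6-[3-(tert-butyldimethylsilyloxy)propanoyl]-2,6-dimethyl-5-(prop-1-en-2-yl)cyclohex-2-en-1-one (acyl cis to isopropenyl) | CC1=CC[C@H](C(C)=C)[C@](C)(C(=O)CCO[Si](C)(C)C(C)(C)C)C1=O | intermediate
7 | (5R,6R)-6-(3-hydroxypropanoyl)-2,6-dimethyl-5-(prop-1-en-2-yl)cyclohex-2-en-1-one | CC1=CC[C@H](C(C)=C)[C@](C)(C(=O)CCO)C1=O | intermediate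
8 | methanesulfonate of the primary alcohol of 7 (ring configuration unchanged) | CC1=CC[C@H](C(C)=C)[C@](C)(C(=O)CCOS(C)(=O)=O)C1=O | intermediate (not isolated)
9 | (5R,6R)-6-acryloyl-2,6-dimethyl-5-(prop-1-en-2-yl)cyclohex-2-en-1-one (acryloyl cis to isopropenyl) | CC1=CC[C@H](C(C)=C)[C@](C)(C(=O)C=C)C1=O | intermediate
10 | (4aR,8aR)-4,4,7,8a-tetramethyl-3,4,4a,5-tetrahydronaphthalene-1,8(2H,8aH)-dione (cis-fused; ketones at C1 and C9, C7=C8) | CC1=CC[C@@H]2C(C)(C)CCC(=O)[C@]2(C)C1=O | intermediate
11 | (4aR,8aS)-8-[dimethyl(phenyl)silyloxy]-4,4,7,8a-tetramethyl-3,4,4a,5,6,8a-hexahydronaphthalen-1(2H)-one | CC1=C(O[Si](C)(C)c3ccccc3)[C@@]2(C)C(=O)CCC(C)(C)[C@H]2CC1 | intermediate (not isolated)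
12 | (4aR,8aS)-2,5,5,8a-tetramethyl-8-oxo-3,4,4a,5,6,7,8,8a-octahydronaphthalen-1-yl trifluoromethanesulfonate | CC1=C(OS(=O)(=O)C(F)(F)F)[C@@]2(C)C(=O)CCC(C)(C)[C@H]2CC1 | intermediate
13 | tributyl(vinyl)stannane | C=C[Sn](CCCC)(CCCC)CCCC | starting material
14 | (4aR,8aS)-8-ethenyl-4,4,7,8a-tetramethyl-3,4,4a,5,6,8a-hexahydronaphthalen-1(2H)-one | CC1=C(C=C)[C@@]2(C)C(=O)CCC(C)(C)[C@H]2CC1 | intermediate
15 | 9-{2-[(4aR,8aS)-2,5,5,8a-tetramethyl-8-oxo-3,4,4a,5,6,7,8,8a-octahydronaphthalen-1-yl]ethyl}-9-borabicyclo[3.3.1]nonane | CC1=C(CCB3C4CCCC3CCC4)[C@@]2(C)C(=O)CCC(C)(C)[C@H]2CC1 | intermediate (not isolated)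
16 | (4aR,8aS)-8-(2-hydroxyethyl)-4,4,7,8a-tetramethyl-3,4,4a,5,6,8a-hexahydronaphthalen-1(2H)-one | CC1=C(CCO)[C@@]2(C)C(=O)CCC(C)(C)[C@H]2CC1 | intermediate
17 | C1 hydrazone of 16 | CC1=C(CCO)[C@@]2(C)C(=NN)CCC(C)(C)[C@H]2CC1 | intermediate (not isolated)
18 | 2-Dec-ethanol, 2-[(4aR,8aS)-2,5,5,8a-tetramethyl-3,4,4a,5,6,7,8,8a-octahydronaphthalen-1-yl]ethanol | CC1=C(CCO)[C@@]2(C)CCCC(C)(C)[C@H]2CC1 | intermediate
19 | 2-Dec-ethyl iodide | CC1=C(CCI)[C@@]2(C)CCCC(C)(C)[C@H]2CC1 | intermediate
20 | triethyl phosphonoacetate | CCOC(=O)CP(=O)(OCC)OCC | starting material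
21 | ethyl 4-Dec-2-(diethoxyphosphoryl)butanoate (epimers at C2 of the butanoate) | CC1=C(CCC(C(=O)OCC)P(=O)(OCC)OCC)[C@@]2(C)CCCC(C)(C)[C@H]2CC1 | intermediate
22 | (E)-3-(tributylstannyl)prop-2-en-1-ol | OC/C=C/[Sn](CCCC)(CCCC)CCCC | starting material
23 | (E)-3-(tributylstannyl)prop-2-enal | O=C/C=C/[Sn](CCCC)(CCCC)CCCC | intermediate
24 | ethyl (2E,4E)-2-(2-Dec-ethyl)-5-(tributylstannyl)penta-2,4-dienoate | CC1=C(CC/C(=C\C=C\[Sn](CCCC)(CCCC)CCCC)C(=O)OCC)[C@@]2(C)CCCC(C)(C)[C@H]2CC1 | intermediate
25 | (2E,4E)-2-(2-Dec-ethyl)-5-(tributylstannyl)penta-2,4-dien-1-ol | CC1=C(CC/C(=C\C=C\[Sn](CCCC)(CCCC)CCCC)CO)[C@@]2(C)CCCC(C)(C)[C@H]2CC1 | intermediate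
26 | 4-bromofuran-2(5H)-one | BrC1=CC(=O)OC1 | starting material
27 | 4-[(1E,3E)-6-Dec-4-(hydroxymethyl)hexa-1,3-dien-1-yl]furan-2(5H)-one, CNP0232848.3, (5R,10S,13E,15E) | CC1=C(CC/C(=C\C=C\C2=CC(=O)OC2)CO)[C@@]2(C)CCCC(C)(C)[C@H]2CC1 | target

**Step count and risks**

Total step count: 16. Longest linear sequence: 15 steps from 1 (steps 1–12 and 14–16); step 13 is a one-step side branch.

Steps most likely to fail:

Step 6. Hydrogen-atom transfer to the acryloyl alkene, or reduction of the C4 radical before it cyclises, may outrun ring closure, so that simple hydrogenation and oligomerisation of the vinyl ketone take over. The fallback makes the same C4 radical without a metal hydride. Setting out from 9, excess HBr in AcOH/CH2Cl2 at 0 °C should add in the Markovnikov sense to the isopropenyl group and in the conjugate sense to the vinyl ketone, giving the dibromide 6-(3-bromopropanoyl)-5-(2-bromopropan-2-yl)-2,6-dimethylcyclohex-2-en-1-one F1. Et3N at 0 °C eliminates HBr from the β-bromo ketone only (E1cB) and returns the vinyl ketone as 6-acryloyl-5-(2-bromopropan-2-yl)-2,6-dimethylcyclohex-2-en-1-one F2. Slow addition of Bu3SnH with AIBN in benzene at 80 °C then generates the tertiary radical by bromine-atom abstraction, and its 6-endo conjugate addition comes back to the route at 10.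

Step 7. Chemoselectivity between the two carbonyl groups may be lost (hydride or silyl transfer at C1), or proton exchange between the fluoride-liberated C9 enolate and C2–H may lead to triflation on the wrong side. The fallback gives up the differentiation. Setting out from 10, excess Li(s-Bu)3BH in THF at −78 °C reduces the enone in 1,4-fashion and the C1 ketone in 1,2-fashion; PhNTf2 then traps the C9 enolate and should leave the hindered C1 alkoxide alone, giving after work-up the hydroxy enol triflate F3 (C1 carbinol configuration irrelevant). Stille coupling with 13 under the conditions of step 8 gives the dienol F4, and Dess–Martin oxidation of the secondary alcohol comes back to the route at 14.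

Step 10. Condensation of hydrazine with the C1 carbonyl, flanked by the quaternary C10 on the concave face of the cis-decalin, may be slow, so that azine formation and thermal decomposition compete at 200 °C. The fallback needs no addition to the carbonyl carbon. Setting out from 14, KN(SiMe3)2 and PhNTf2 in THF at −78 °C give the C1 enol triflate F5 (C2 is the only enolisable position). Pd(OAc)2, PPh3, Bu3N and HCO2H in DMF reduce it to the C1=C2 alkene, the triene F6. 9-BBN hydroborates only the terminal vinyl group to the alkylborane F7, which aq. NaOH/H2O2 oxidises in the same flask to the dienol F8. Diimide generated from 2-nitrobenzenesulfonyl hydrazide and Et3N then saturates the cis-disubstituted C1=C2 bond and leaves the tetrasubstituted C8=C9 bond, coming back to the route at 18.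

Further compounds
F1 | step 6 | 6-(3-bromopropanoyl)-5-(2-bromopropan-2-yl)-2,6-dimethylcyclohex-2-en-1-one (ring configuration as in 9) | CC1=CC[C@H](C(C)(C)Br)[C@](C)(C(=O)CCBr)C1=O
F2 | step 6 | 6-acryloyl-5-(2-bromopropan-2-yl)-2,6-dimethylcyclohex-2-en-1-one (ring configuration as in 9) | CC1=CC[C@H](C(C)(C)Br)[C@](C)(C(=O)C=C)C1=O
F3 | step 7 | hydroxy enol triflate, the C1 alcohol corresponding to 12 | CC1=C(OS(=O)(=O)C(F)(F)F)[C@@]2(C)C(O)CCC(C)(C)[C@H]2CC1
F4 | step 7 | dienol, the C1 alcohol corresponding to 14 | CC1=C(C=C)[C@@]2(C)C(O)CCC(C)(C)[C@H]2CC1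
F5 | step 10 | C1 enol triflate of 14 (C1=C2) | CC1=C(C=C)[C@@]2(C)C(OS(=O)(=O)C(F)(F)F)=CCC(C)(C)[C@H]2CC1
F6 | step 10 | triene with C1=C2, C8=C9 and the C9 vinyl group | CC1=C(C=C)[C@@]2(C)C=CCC(C)(C)[C@H]2CC1
F7 | step 10 | alkylborane, the 9-BBN adduct of F6 at C12 | CC1=C(CCB3C4CCCC3CCC4)[C@@]2(C)C=CCC(C)(C)[C@H]2CC1
F8 | step 10 | dienol, the C1=C2 unsaturated analogue of 18 | CC1=C(CCO)[C@@]2(C)C=CCC(C)(C)[C@H]2CC1
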